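The triene is cut at the pyranone-side C=C (Horner–Wadsworth–Emmons) and at the two C=C bonds nearer the ring (two Wittig homologations), leaving a 2-(1-phosphonoethyl)-6-methoxy-3,5-dimethylpyran-4-one and a cyclohexane core with an aldehyde-level carbon on C1; the core is then cut at C1–C6 and C2–C3 ([4+2]).
Enabling feature: on the cyclohexane (C1 side-chain CH, C2 CHMe, C3 C(Me)OH, C4 CHOAc, C5 C(Me)OH, C6 CHOAc), C1 and C2 bear cis carbon substituents that are the two ends of a butenolide (lactone carbonyl on C1, acetal carbon on C2 as a latent methyl), and C3–C6 with their two methyls and the C4 and C6 oxygens are the carbons of a 1-methoxy-2-methyl-3-silyloxypenta-1,3-diene.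
Forward order: the furanone ring (from furfural) and the diene are made, the cycloaddition closes the only carbocycle cis-fused to the lactone, the ring is oxygenated (C5/C6, then C3, then C4), the lactone acetal is unravelled into the C2 methyl and a C1 enoate, the chain is grown to the dienal, the separately made pyranone ring is joined last, then deprotection and diacetylation.
Stereochemistry: (−)-menthol gives a crystalline (5R) acetal whose menthyloxy group fixes the diene face and hence C1 and C2 in absolute terms; C5/C6, C3 and C4 follow by substrate control (oxidants add to the face away from the lactone, hydride anti to the axial C–O bonds); the three E alkenes come from stabilised ylide and phosphonate olefinations.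
Convention: ring numbering as above; lower face = face of the C1 and C2 carbon substituents and of the C3 and C5 methyls, upper face = face of the four oxygens; the target is (1R,2S,3R,4R,5S,6S) in this numbering.

Key step: step 5

Remark: the two phosphoranes, 2-(phenylsulfonyl)-3-phenyloxaziridine and N-methoxy-N-methylpropanamide are taken as purchased reagents, and the species numbered as non-isolated intermediates are those present in the flask between two successive operations of one step.

Step 1
Reactants: 1 furfural
Product: 2 5-hydroxyfuran-2(5H)-one (racemic)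
Conditions: O2, hν, rose bengal (cat.), MeOH, rt
Reagents that add atoms: oxygen, O=O
Why: Dye-sensitised singlet-oxygen [4+2] addition to the furan (photooxygenation) gives an endoperoxide that methanol opens with loss of the formyl carbon as methyl formate, leaving the racemic γ-hydroxybutenolide.

Step 2
Reactants: 2 5-hydroxyfuran-2(5H)-one; 3 (−)-menthol
Product: 4 (5R)-5-[(1R,2S,5R)-menthyloxy]furan-2(5H)-one
Conditions: CSA (cat.), PhMe, reflux, −H2O; crystallisation from hexane, mother liquor re-equilibrated with CSA
Reagents that add atoms: none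
Why: Acid-catalysed acetalisation of the lactol gives both C5 epimers, which interconvert under acid, so crystallisation of the less soluble (5R) epimer should set the acetal stereocentre and allow the mother liquor to be recycled.

Step 3
Reactants: 5 pentan-3-one
Product: 7 (E)-1-methoxy-2-methylpent-1-en-3-one, via sodium enolate 6 (not isolated)
Conditions: NaOMe, HCO2Et, Et2O, 0 °C → rt; then Me2SO4, DMF, rt
Reagents that add atoms: ethyl formate, CCOC=O; sodium methoxide, [Na+].[O-]C (sodium of 6); dimethyl sulfate, COS(=O)(=O)OC
Why: Claisen-type formylation of the ketone enolate gives the sodium salt of the hydroxymethylene ketone, whose oxygen terminus is O-methylated by the hard sulfate to the thermodynamically favoured (E)-β-methoxy enone.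

Step 4
Reactants: 7 (E)-1-methoxy-2-methylpent-1-en-3-one
Product: 8 (1E,3Z)-1-methoxy-2-methyl-3-(trimethylsilyloxy)penta-1,3-diene
Conditions: TMSOTf, Et3N, Et2O, 0 °C
Reagents that add atoms: trimethylsilyl triflate, C[Si](C)(C)OS(=O)(=O)C(F)(F)F
Why: Soft enolisation (silyl triflate with amine base) of the ethyl ketone should give the silyl dienol ether with the terminal methyl cis to the silyloxy group (3Z), so that in the s-cis diene this methyl and the methoxy group both point outward.

Step 5
Reactants: 4 (5R)-5-menthyloxyfuran-2(5H)-one; 8 (1E,3Z)-1-methoxy-2-methyl-3-(trimethylsilyloxy)penta-1,3-diene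
Product: 10 cis-fused enone lactone acetal, via silyl enol ether cycloadduct 9 (not isolated)
Conditions: PhMe, 110 °C, sealed tube, 8 in excess; then TFA (cat.), CH2Cl2, 0 °C; aq. NaHCO3
Reagents that add atoms: none
Why: This is a thermal normal-electron-demand Diels–Alder reaction in which the electron-rich diene 8 and the electron-poor butenolide 4 combine in a concerted, asynchronous, suprafacial [4+2] cycloaddition, after which acid expels the allylic methoxy group of cycloadduct 9 with desilylation to unmask the enone. The closest known reaction type is the thermal cycloaddition of 5-alkoxybutenolides carrying a menthyl auxiliary with 1-alkoxy-3-silyloxybutadienes followed by acid treatment. The cyclohexene ring closes by intermolecular [4+2] cycloaddition, forming C1–C6 and C2–C3 at once, and is necessarily cis-fused to the lactone because the dienophile alkene is locked cis in the five-membered ring. C1 and C2 are controlled by the (R)-configured menthyloxy acetal carbon next to the reacting alkene, which shields one face so that the diene adds anti to it; C3 is controlled by the endo transition state together with the outward terminal methyl of the diene and is re-formed in step 8, and the C6 methoxy centre of 9 is lost on elimination. The step needs facial selectivity, secured by the bulky menthyloxy group, and regioselectivity, secured by the polarised diene, whose nucleophilic methyl-bearing terminus bonds to the electrophilic β-carbon of the butenolide.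

Step 6
Reactants: 10 cis-fused enone lactone acetal
Product: 11 C5,C6-diol
Conditions: OsO4 (cat.), NMO, citric acid, t-BuOH/H2O, rt
Reagents that add atoms: N-methylmorpholine N-oxide, C[N+]1([O-])CCOCC1, and water, O, which supply the two hydroxyl oxygens through OsO4, O=[Os](=O)(=O)=O
Why: Catalytic syn-dihydroxylation with OsO4 and N-oxide reoxidant (citric acid keeps the electron-poor enone turning over and prevents retro-aldol cleavage) should occur on the convex upper face of the cis-fused bicycle, anti to the lactone carbon on C1, which sets C5 and C6 with both oxygens cis to each other and trans to the C1/C2 carbon substituents.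

Step 7
Reactants: 11 C5,C6-diol
Product: 12 C5,C6-acetonide ketone
Conditions: Me2C(OMe)2, PPTS (cat.), acetone, rt
Reagents that add atoms: 2,2-dimethoxypropane, COC(C)(C)OC
Why: Acid-catalysed transketalisation ties the cis tertiary/secondary diol into a dioxolane, which protects the β-hydroxy ketone against retro-aldol cleavage and leaves C3 as the only enolisable ketone position.

Step 8
Reactants: 12 C5,C6-acetonide ketone
Product: 14 C3-hydroxy ketone, via potassium enolate 13 (not isolated)
Conditions: KN(SiMe3)2, THF, −78 °C; 2-(phenylsulfonyl)-3-phenyloxaziridine, −78 °C; aq. NH4Cl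
Reagents that add atoms: potassium bis(trimethylsilyl)amide, C[Si](C)(C)[N-][Si](C)(C)C.[K+] (potassium of 13); 2-(phenylsulfonyl)-3-phenyloxaziridine, O=S(=O)(c1ccccc1)N1OC1c1ccccc1
Why: Enolate hydroxylation: kinetic deprotonation of the ketone at C3 (axial hydrogen on the upper face, more acidic than the lactone α-position) followed by electrophilic oxygen transfer from the N-sulfonyloxaziridine on the upper face, anti to the lactone ring carbon on the adjacent C2, should place the C3 hydroxyl on the upper face and keep the methyl on the lower face.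

Step 9
Reactants: 14 C3-hydroxy ketone
Product: 15 C3,C4-diol
Conditions: NaBH4, CeCl3·7H2O, MeOH, −78 → −40 °C
Reagents that add atoms: none
Why: Borohydride reduction under Luche-type conditions: with the C3 hydroxyl and the C5 dioxolane oxygen both axial on the upper face (the other chair would put three carbon substituents syn-axial), the small hydride should attack antiperiplanar to these two C–O bonds from the lower face and give the equatorial C4 alcohol cis to both neighbours, while the cerium salt keeps the medium non-basic so that the acylal lactone survives.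

Step 10
Reactants: 15 C3,C4-diol
Product: 16 bis-acetonide lactone acetal
Conditions: 2-methoxypropene, PPTS (cat.), CH2Cl2, 0 °C
Reagents that add atoms: 2-methoxypropene, COC(C)=C
Why: Kinetic acid-catalysed ketalisation with the enol ether closes a second cis-fused dioxolane over the C3/C4 diol without exchanging the first one.

Step 11
Reactants: 16 bis-acetonide lactone acetal
Product: 18 bis-acetonide γ-lactone, via potassium hydroxy carboxylate 17 (not isolated)
Conditions: NaBH4, KOH, THF/H2O, 0 °C → rt; then aq. HCl to pH 3, rt
Reagents that add atoms: potassium hydroxide, [K+].[OH-] (potassium and carboxylate oxygen of 17)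
Why: Saponification–reduction–lactonisation: hydroxide opens the acylal-type lactone, the released hemiacetal collapses to menthol and the C2 aldehyde, which borohydride already present reduces before it can epimerise, and acidification closes the cis γ-hydroxy acid to the γ-lactone (the lower-face carboxyl cannot reach any ring oxygen), so the former acetal carbon is now at the alcohol level while the C1 carbon stays at the acid level.

Step 12
Reactants: 18 bis-acetonide γ-lactone
Product: 19 lactol
Conditions: i-Bu2AlH, CH2Cl2, −78 °C; aq. KNaC4H4O6 (potassium sodium tartrate)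
Reagents that add atoms: none
Why: Partial reduction of the γ-lactone by the aluminium hydride at low temperature stops at the tetrahedral aluminate, which gives the lactol on work-up (the new anomeric centre is of no consequence).

Step 13
Reactants: 19 lactol
Product: 20 hydroxy enoate
Conditions: Ph3P=C(Me)CO2Et, PhMe, 80 °C
Reagents that add atoms: ethyl 2-(triphenylphosphoranylidene)propanoate, CCOC(=O)C(C)=P(c1ccccc1)(c1ccccc1)c1ccccc1
Why: The lactol reacts through its hydroxy aldehyde tautomer in a Wittig reaction with the stabilised ylide, which should give the (E)-2-methyl enoate without base that could epimerise C1 and frees the C2 hydroxymethyl group.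

Step 14
Reactants: 20 hydroxy enoate
Product: 21 iodide
Conditions: I2, PPh3, imidazole, CH2Cl2, 0 °C → rt
Reagents that add atoms: iodine, II
Why: Appel-type iodination (alkoxyphosphonium ion displaced by iodide) should convert the primary alcohol, whose β-carbon is tertiary and not quaternary, into the iodide under neutral conditions.

Step 15
Reactants: 21 iodide
Product: 22 allylic alcohol
Conditions: LiAlH4, THF, 0 °C → rt
Reagents that add atoms: none
Why: Hydride reduction by LiAlH4 displaces the primary iodide (completing the C2 methyl) and reduces the conjugated ester by 1,2-addition to the allylic alcohol in one operation, the ketals being inert.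

Step 16
Reactants: 22 allylic alcohol
Product: 23 enal
Conditions: MnO2, CH2Cl2, rt
Reagents that add atoms: none
Why: Chemoselective allylic oxidation on MnO2 should give the (E)-enal without touching the ketals or the alkene geometry.

Step 17
Reactants: 23 enal
Product: 24 dienal
Conditions: Ph3P=CHCHO, PhMe, 80 °C
Reagents that add atoms: (triphenylphosphoranylidene)acetaldehyde, O=CC=P(c1ccccc1)(c1ccccc1)c1ccccc1
Why: Wittig two-carbon homologation with the stabilised formyl ylide should give the (2E,4E)-dienal, the new disubstituted alkene forming E as usual for stabilised ylides.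

Step 18
Reactants: 25 ethyl 2-methyl-3-oxopentanoate
Product: 28 6-ethyl-4-hydroxy-3,5-dimethyl-2H-pyran-2-one, via ketoester dianion 26 (not isolated), via diketo ester 27 (not isolated)
Conditions: NaH, THF, 0 °C; n-BuLi, 0 °C; EtC(O)N(OMe)Me; aq. NH4Cl; then DBU, PhMe, reflux
Reagents that add atoms: sodium hydride, [Na+].[H-], and n-butyllithium, [Li]CCCC (metals of 26); N-methoxy-N-methylpropanamide, CCC(=O)N(C)OC
Why: γ-Acylation of the ketoester dianion by the N-methoxy-N-methylamide (its chelated tetrahedral adduct prevents over-addition) gives the 3,5-diketo ester, which under amidine base lactonises through the C5 enol oxygen with loss of ethanol to the 4-hydroxy-2-pyranone (Claisen-type condensation and cyclisation).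

Step 19
Reactants: 28 6-ethyl-4-hydroxy-3,5-dimethyl-2H-pyran-2-one
Product: 29 2-ethyl-6-methoxy-3,5-dimethyl-4H-pyran-4-one
Conditions: MeOTf, CH2Cl2, rt; aq. NaHCO3
Reagents that add atoms: methyl triflate, COS(=O)(=O)C(F)(F)F
Why: Regioselective O-alkylation: the hard methylating agent should attack the most nucleophilic site of the neutral 4-hydroxy-2-pyranone, the lactone carbonyl oxygen, giving a 4-hydroxy-2-methoxypyrylium salt that loses a proton to the 2-methoxy-4-pyranone (any 4-methoxy-2-pyranone isomer is removed by chromatography).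

Step 20
Reactants: 29 2-ethyl-6-methoxy-3,5-dimethyl-4H-pyran-4-one
Product: 31 diethyl [1-(6-methoxy-3,5-dimethyl-4-oxo-4H-pyran-2-yl)ethyl]phosphonate, via lithiated pyranone 30 (not isolated)
Conditions: LiN(SiMe3)2 (2.2 equiv), THF, −78 °C; ClP(O)(OEt)2; aq. NH4Cl
Reagents that add atoms: lithium bis(trimethylsilyl)amide, C[Si](C)(C)[N-][Si](C)(C)C.[Li+] (lithium of 30); diethyl chlorophosphate, CCOP(=O)(Cl)OCC
Why: Lateral deprotonation of the vinylogously activated CH2 of the 2-ethyl group and C-phosphorylation with the chlorophosphate should give the phosphonate, the second equivalent of base being taken up by the more acidic product (the new stereocentre is racemic and disappears in step 21).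

Step 21
Reactants: 24 dienal; 31 diethyl [1-(6-methoxy-3,5-dimethyl-4-oxo-4H-pyran-2-yl)ethyl]phosphonate
Product: 33 bis-acetonide of the side-chain tetraol, via lithium phosphonate carbanion 32 (not isolated)
Conditions: LiN(SiMe3)2, THF, −78 °C; then 24, −78 °C → rt
Reagents that add atoms: lithium bis(trimethylsilyl)amide, C[Si](C)(C)[N-][Si](C)(C)C.[Li+] (lithium of 32)
Why: Horner–Wadsworth–Emmons olefination: the pyranone-stabilised phosphonate carbanion adds reversibly to the unhindered dienal and eliminates phosphate, which should give the E trisubstituted alkene (pyranone trans to the chain) and complete the all-E triene, the ketals tolerating the base.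

Step 22
Reactants: 33 bis-acetonide of the side-chain tetraol
Product: 34 tetraol
Conditions: AcOH/H2O (4:1), 45 °C
Reagents that add atoms: none
Why: Acid-catalysed ketal hydrolysis of the two isopropylidene groups, which crowd each other on one face and should therefore be labile, releases the tetraol under conditions mild enough for the triene and the vinylogous ester of the pyranone.

Step 23
Reactants: 34 tetraol
Product: 35 amaurone B
Conditions: Ac2O, pyridine, DMAP (cat.), CH2Cl2, 0 °C → rt
Reagents that add atoms: acetic anhydride, CC(=O)OC(C)=O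
Why: Nucleophile-catalysed acylation should acetylate the two secondary hydroxyls (C4, C6) and leave the two hindered tertiary hydroxyls (C3, C5) free, giving the diacetate.

Compound list
1 | furfural (furan-2-carbaldehyde) | O=Cc1ccco1 | starting material
2 | 5-hydroxyfuran-2(5H)-one, racemic lactol | O=C1C=CC(O)O1 | intermediate
3 | (−)-menthol, (1R,2S,5R)-5-methyl-2-(propan-2-yl)cyclohexan-1-ol | CC(C)[C@@H]1CC[C@@H](C)C[C@H]1O | starting material
4 | (5R)-5-[(1R,2S,5R)-menthyloxy]furan-2(5H)-one | O=C1C=C[C@H](O[C@@H]2C[C@H](C)CC[C@H]2C(C)C)O1 | intermediate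
5 | pentan-3-one | CCC(=O)CC | starting material
6 | sodium 2-methyl-3-oxopent-1-en-1-olate (not isolated) | CCC(=O)C(C)=C[O-].[Na+] | intermediate
7 | (E)-1-methoxy-2-methylpent-1-en-3-one | CCC(=O)/C(C)=C/OC | intermediate
8 | (1E,3Z)-1-methoxy-2-methyl-3-(trimethylsilyloxy)penta-1,3-diene | CO/C=C(C)/C(O[Si](C)(C)C)=C/C | intermediate
9 | silyl enol ether cycloadduct (not isolated): cis-fused cyclohexene lactone acetal, lactone C=O on C1 and (R)-menthyloxy acetal carbon on C2 (lower face), C3 methyl and C6 methoxy on the lower face, C4(OSiMe3)=C5(Me) | O=C1O[C@@H](O[C@@H]3C[C@H](C)CC[C@H]3C(C)C)[C@H]2[C@@H]1[C@@H](OC)C(C)=C(O[Si](C)(C)C)[C@H]2C | intermediate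
10 | cis-fused enone lactone acetal: lactone C=O on C1 and (R)-menthyloxy acetal carbon on C2 (lower face), C3 methyl on the lower face, C4 ketone, C5(Me)=C6H | O=C1O[C@@H](O[C@@H]3C[C@H](C)CC[C@H]3C(C)C)[C@H]2[C@@H]1C=C(C)C(=O)[C@H]2C | intermediate
11 | C5,C6-diol: as 10 with C5(OH)(Me) and C6(OH), both hydroxyls on the upper face | O=C1O[C@@H](O[C@@H]3C[C@H](C)CC[C@H]3C(C)C)[C@H]2[C@@H]1[C@H](O)[C@](C)(O)C(=O)[C@H]2C | intermediate
12 | C5,C6-acetonide ketone: isopropylidene ketal of 11, dioxolane cis-fused on the upper face | O=C1O[C@@H](O[C@@H]3C[C@H](C)CC[C@H]3C(C)C)[C@H]2[C@@H]1[C@@H]4OC(C)(C)O[C@]4(C)C(=O)[C@H]2C | intermediate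
13 | potassium enolate of 12, C3=C4–OK (not isolated) | O=C1O[C@@H](O[C@@H]3C[C@H](C)CC[C@H]3C(C)C)[C@H]2[C@@H]1[C@@H]4OC(C)(C)O[C@]4(C)C([O-])=C2C.[K+] | intermediate
14 | C3-hydroxy ketone: as 12 with C3(OH)(Me), hydroxyl on the upper face, methyl on the lower face | O=C1O[C@@H](O[C@@H]3C[C@H](C)CC[C@H]3C(C)C)[C@H]2[C@@H]1[C@@H]4OC(C)(C)O[C@]4(C)C(=O)[C@]2(C)O | intermediate
15 | C3,C4-diol: as 14 with C4 carbinol, hydroxyl on the upper face | O=C1O[C@@H](O[C@@H]3C[C@H](C)CC[C@H]3C(C)C)[C@H]2[C@@H]1[C@@H]4OC(C)(C)O[C@]4(C)[C@H](O)[C@]2(C)O | intermediate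
16 | bis-acetonide lactone acetal: C3,C4- and C5,C6-isopropylidene ketals on the upper face, menthyloxy lactone acetal on the lower face | O=C1O[C@@H](O[C@@H]3C[C@H](C)CC[C@H]3C(C)C)[C@H]2[C@@H]1[C@@H]4OC(C)(C)O[C@]4(C)[C@@H]5OC(C)(C)O[C@]25C | intermediate
17 | potassium hydroxy carboxylate (not isolated): C1–CO2K and C2–CH2OH on the lower face, bis-acetonide | [K+].[O-]C(=O)[C@@H]1[C@H](CO)[C@@]2(C)OC(C)(C)O[C@H]2[C@@]3(C)OC(C)(C)O[C@@H]13 | intermediate
18 | bis-acetonide γ-lactone: C1–C(=O)–O–CH2–C2 cis-fused on the lower face | O=C1OC[C@H]2[C@@H]1[C@@H]3OC(C)(C)O[C@]3(C)[C@@H]4OC(C)(C)O[C@]24C | intermediate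
19 | lactol: as 18 with the lactone carbonyl reduced to CH(OH), anomer mixture | OC1OC[C@H]2[C@@H]1[C@@H]3OC(C)(C)O[C@]3(C)[C@@H]4OC(C)(C)O[C@]24C | intermediate
20 | hydroxy enoate: ethyl (E)-2-methylprop-2-enoate attached through its C3 to ring C1, CH2OH on C2, bis-acetonide | CCOC(=O)/C(C)=C/[C@@H]1[C@H](CO)[C@@]2(C)OC(C)(C)O[C@H]2[C@@]3(C)OC(C)(C)O[C@@H]13 | intermediate
21 | iodide: as 20 with CH2I on C2 | CCOC(=O)/C(C)=C/[C@@H]1[C@H](CI)[C@@]2(C)OC(C)(C)O[C@H]2[C@@]3(C)OC(C)(C)O[C@@H]13 | intermediate
22 | allylic alcohol: (E)-2-methylprop-2-en-1-ol attached through its C3 to ring C1, methyl on C2 (lower face), bis-acetonide | OC/C(C)=C/[C@@H]1[C@H](C)[C@@]2(C)OC(C)(C)O[C@H]2[C@@]3(C)OC(C)(C)O[C@@H]13 | intermediate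
23 | enal: (E)-2-methylprop-2-enal attached through its C3 to ring C1 | O=C/C(C)=C/[C@@H]1[C@H](C)[C@@]2(C)OC(C)(C)O[C@H]2[C@@]3(C)OC(C)(C)O[C@@H]13 | intermediate
24 | dienal: (2E,4E)-4-methylpenta-2,4-dienal attached through its C5 to ring C1 | O=C/C=C/C(C)=C/[C@@H]1[C@H](C)[C@@]2(C)OC(C)(C)O[C@H]2[C@@]3(C)OC(C)(C)O[C@@H]13 | intermediate
25 | ethyl 2-methyl-3-oxopentanoate (racemic) | CCC(=O)C(C)C(=O)OCC | starting material
26 | sodium lithium dianion of 25 at C2 and C4 (not isolated) | C[CH-]C(=O)[C-](C)C(=O)OCC.[Na+].[Li+] | intermediate
27 | ethyl 2,4-dimethyl-3,5-dioxoheptanoate (not isolated, stereoisomer and tautomer mixture) | CCC(=O)C(C)C(=O)C(C)C(=O)OCC | intermediate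
28 | 6-ethyl-4-hydroxy-3,5-dimethyl-2H-pyran-2-one | CCc1oc(=O)c(C)c(O)c1C | intermediate
29 | 2-ethyl-6-methoxy-3,5-dimethyl-4H-pyran-4-one | CCc1oc(OC)c(C)c(=O)c1C | intermediate
30 | lithiated pyranone, lithium 1-(6-methoxy-3,5-dimethyl-4-oxo-4H-pyran-2-yl)ethanide (not isolated) | C[CH-]c1oc(OC)c(C)c(=O)c1C.[Li+] | intermediate
31 | diethyl [1-(6-methoxy-3,5-dimethyl-4-oxo-4H-pyran-2-yl)ethyl]phosphonate (racemic) | CCOP(=O)(OCC)C(C)c1oc(OC)c(C)c(=O)c1C | intermediate
32 | lithium carbanion of 31 (not isolated) | CCOP(=O)(OCC)[C-](C)c1oc(OC)c(C)c(=O)c1C.[Li+] | intermediate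
33 | bis-acetonide of the side-chain tetraol: all-E triene pyranone on C1, C2 methyl, 3,4:5,6-di-O-isopropylidene | COc1oc(/C(C)=C/C=C/C(C)=C/[C@@H]2[C@H](C)[C@@]3(C)OC(C)(C)O[C@H]3[C@@]4(C)OC(C)(C)O[C@@H]24)c(C)c(=O)c1C | intermediate
34 | tetraol: as 35 with free hydroxyls at C4 and C6 | COc1oc(/C(C)=C/C=C/C(C)=C/[C@@H]2[C@H](C)[C@@](C)(O)[C@@H](O)[C@@](C)(O)[C@H]2O)c(C)c(=O)c1C | intermediate
35 | amaurone B | COc1oc(/C(C)=C/C=C/C(C)=C/[C@@H]2[C@H](C)[C@@](C)(O)[C@@H](OC(C)=O)[C@@](C)(O)[C@H]2OC(C)=O)c(C)c(=O)c1C | target

Total step count: 23.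
Longest linear sequence: 18 steps (pentan-3-one 5 to 35 through steps 3–17 and 21–23; the same length from furfural 1).

Steps most likely to fail

Step 9. The hydride may be delivered from the upper face (for example through borohydride bound to the C3 hydroxyl) or attack with poor facial selectivity, which would give the C4 epimer. The fallback sets out from 12 and returns at 16. The potassium enolate of 12 is trapped with PhNTf2 (KN(SiMe3)2, THF, −78 °C) as the C3=C4 enol triflate F1. Palladium-catalysed formate reduction (Pd(OAc)2, PPh3, Bu3N, HCO2H, DMF, 60 °C) gives the trisubstituted C3=C4 alkene F2, and aqueous acetic acid frees the allylic diol F3. Stoichiometric OsO4 with TMEDA in CH2Cl2 at −78 °C, hydrogen-bond-directed by the tertiary allylic C5 hydroxyl and matched with the convex face, then delivers the C3 and C4 oxygens together on the upper face in the tetraol F4. Ketalisation with Me2C(OMe)2 and PPTS gives 16.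

Step 11. The transient C2 aldehyde may enolise in the alkaline medium before it is reduced, which would erode the cis C1/C2 relationship. The fallback sets out from 16 and returns at 18. LiAlH4 (THF, 0 °C) reduces the lactone carbonyl and the acetal carbon together, with release of menthol, to the bis(hydroxymethyl) diol F5, so that no aldehyde is exposed to base. Ag2CO3 on Celite in refluxing benzene then oxidises the less hindered, equatorial C1 hydroxymethyl group to the lactol and on to the lactone 18.

Step 17. The formyl ylide may react sluggishly with the hindered α-methyl enal and homologate the product dienal further. The fallback sets out from 23 and returns at 24. A Horner–Wadsworth–Emmons reaction with triethyl phosphonoacetate (NaH, THF, 0 °C) gives the dienoate F6, i-Bu2AlH (CH2Cl2, −78 °C) reduces it to the dienol F7, and MnO2 oxidises this to the dienal 24.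

Further compounds
F1 | step 9 | C3=C4 enol triflate of 12 | O=C1O[C@@H](O[C@@H]3C[C@H](C)CC[C@H]3C(C)C)[C@H]2[C@@H]1[C@@H]4OC(C)(C)O[C@]4(C)C(OS(=O)(=O)C(F)(F)F)=C2C
F2 | step 9 | C3=C4 alkene with C5,C6-acetonide | O=C1O[C@@H](O[C@@H]3C[C@H](C)CC[C@H]3C(C)C)[C@H]2[C@@H]1[C@@H]4OC(C)(C)O[C@]4(C)C=C2C
F3 | step 9 | allylic C5,C6-diol with C3=C4 alkene | O=C1O[C@@H](O[C@@H]3C[C@H](C)CC[C@H]3C(C)C)[C@H]2[C@@H]1[C@H](O)[C@](C)(O)C=C2C
F4 | step 9 | C3,C4,C5,C6-tetraol lactone acetal, all hydroxyls on the upper face | O=C1O[C@@H](O[C@@H]3C[C@H](C)CC[C@H]3C(C)C)[C@H]2[C@@H]1[C@H](O)[C@](C)(O)[C@H](O)[C@]2(C)O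
F5 | step 11 | C1,C2-bis(hydroxymethyl) bis-acetonide diol | OC[C@@H]1[C@H](CO)[C@@]2(C)OC(C)(C)O[C@H]2[C@@]3(C)OC(C)(C)O[C@@H]13
F6 | step 17 | ethyl (2E,4E)-4-methylpenta-2,4-dienoate attached through C5 to ring C1 | CCOC(=O)/C=C/C(C)=C/[C@@H]1[C@H](C)[C@@]2(C)OC(C)(C)O[C@H]2[C@@]3(C)OC(C)(C)O[C@@H]13
F7 | step 17 | (2E,4E)-4-methylpenta-2,4-dien-1-ol attached through C5 to ring C1 | OC/C=C/C(C)=C/[C@@H]1[C@H](C)[C@@]2(C)OC(C)(C)O[C@H]2[C@@]3(C)OC(C)(C)O[C@@H]13
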